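**Retrosynthetic overview**
- The tertiary alcohol is installed last, by Markovnikov hydration of the isopropenyl tricycle.
- The bridging cyclopentanone (ring B, which creates the bicyclo[3.2.1]octane) and the gem-dimethylcyclopentane (ring C) are cut together. They come from one oxidative radical cascade (two 5-exo closures, ring B then ring C) of a monocyclic dearomatised 4,6-diprenyl acyl-triketone, whose single quaternary stereocentre controls both bridgeheads.
- Ring A is cut across into two halves of similar size: a chiral 2-methyl-2-prenylmalonate (mixed methyl/tert-butyl ester) and an open-chain prenylated 1,3-diketone. They are joined late by dianion γ-acylation and Dieckmann closure. Ring order: A, then B, then C.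
- The malonate comes from methyl propanoate by carboxylation and enantioselective phase-transfer prenylation. The diketone comes from a Carroll-derived methyl ketone and an isobutyryl Weinreb amide.

Assumption: the (R) sense of the phase-transfer prenylation in step 2 is taken by analogy with related cinchona-catalysed malonate alkylations; if the (S)-malonate prevails, the pseudo-enantiomeric N-(9-anthracenylmethyl)cinchoninium chloride is used.

**Route**

Step 1
Reactants: 1 methyl propanoate
Product: 2 1-tert-butyl 3-methyl 2-methylpropanedioate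
Conditions: LiN(iPr)2 (2.1 equiv), THF, −78 °C; Boc2O (1.0 equiv), −78 → −20 °C; 1 M HCl
Reagents that add atoms: di-tert-butyl dicarbonate (Boc2O), CC(C)(C)OC(=O)OC(=O)OC(C)(C)C
Why: Claisen-type C-acylation (tert-butoxycarbonylation) of the lithium ester enolate, in which the second equivalent of base holds the more acidic malonate product as its enolate so that it neither quenches unreacted enolate nor is acylated again, and no fixed stereocentre is formed.

Step 2
Reactants: 2 1-tert-butyl 3-methyl 2-methylpropanedioate; 3 1-bromo-3-methylbut-2-ene (prenyl bromide)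
Product: 4 1-tert-butyl 3-methyl (2R)-2-methyl-2-(3-methylbut-2-en-1-yl)propanedioate
Conditions: 3 (1.5 equiv), N-(9-anthracenylmethyl)cinchonidinium chloride (10 mol %), 50% aq. KOH, toluene, −20 °C
Reagents that add atoms: none
Why: Enantioselective phase-transfer-catalysed SN2 alkylation, in which the chiral ammonium cation pairs with the malonate enolate, whose faces are differentiated by the bulky tert-butyl against the small methyl ester, so the allylic bromide enters on one face and sets the quaternary (R) centre, which has no α-hydrogen and cannot racemise.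

Step 3
Reactants: 5 methyl 3-oxobutanoate (methyl acetoacetate); 6 2-methylbut-3-en-2-ol
Product: 9 6-methylhept-5-en-2-one, via allylic acetoacetate 7 (not isolated), via β-keto acid 8 (not isolated)
Conditions: Al(OiPr)3 (3 mol %), neat, 150–170 °C, MeOH distilled off
Reagents that add atoms: none
Why: Carroll rearrangement, in which transesterification gives the tertiary allylic acetoacetate, its enol undergoes a [3,3]-sigmatropic shift to the unsubstituted alkene terminus and the resulting β-keto acid loses CO2, with no stereocentre formed.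

Step 4
Reactants: 10 2-methylpropanoyl chloride
Product: 11 N-methoxy-N,2-dimethylpropanamide
Conditions: MeNH(OMe)·HCl (1.05 equiv), aq. NaOH (2.2 equiv), CH2Cl2, 0 °C
Reagents that add atoms: N,O-dimethylhydroxylamine hydrochloride, CNOC.Cl
Why: Schotten–Baumann N-acylation giving the Weinreb amide, an acyl donor that transfers the isobutyryl group to a carbon nucleophile only once.

Step 5
Reactants: 9 6-methylhept-5-en-2-one; 11 N-methoxy-N,2-dimethylpropanamide
Product: 12 2,9-dimethyldec-8-ene-3,5-dione
Conditions: 9 (1.2 equiv), LiN(iPr)2 (1.2 equiv), THF, −78 °C; 11, −78 °C → rt; 1 M HCl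
Reagents that add atoms: none
Why: Crossed Claisen-type C-acylation, in which LiN(iPr)2 at −78 °C removes a methyl proton (kinetic enolate) and the Weinreb amide acylates that carbon cleanly without O-acylation or double acylation.

Step 6
Reactants: 4 1-tert-butyl 3-methyl (2R)-2-methyl-2-(3-methylbut-2-en-1-yl)propanedioate; 12 2,9-dimethyldec-8-ene-3,5-dione
Product: 14 (6R)-3,5-dihydroxy-6-methyl-4,6-bis(3-methylbut-2-en-1-yl)-2-(2-methylpropanoyl)cyclohexa-2,4-dien-1-one, via open-chain triketo ester 13 (not isolated)
Conditions: 12 (1.3 equiv), LiN(iPr)2 (3.9 equiv), THF, −78 → 0 °C; 4, 0 °C → rt, then 60 °C; 1 M HCl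
Reagents that add atoms: none
Why: Hauser–Harris γ-acylation of the 1,3-diketone dianion at its terminal CH2 carbon by the less hindered methyl ester, followed by Dieckmann (intramolecular Claisen) closure of the central carbon onto the tert-butyl ester, builds ring A in one flask and carries the quaternary centre of 4 over unchanged as C-6, its sense fixed by which ester reacts first.

Step 7
Reactants: 14 (6R)-3,5-dihydroxy-6-methyl-4,6-bis(3-methylbut-2-en-1-yl)-2-(2-methylpropanoyl)cyclohexa-2,4-dien-1-one
Product: 15 (1S,3R,5S,7S)-8-hydroxy-4,4,7-trimethyl-9-(2-methylpropanoyl)-3-(prop-1-en-2-yl)tricyclo[5.3.1.0^{1,5}]undec-8-ene-10,11-dione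
Conditions: Mn(OAc)3·2H2O (2.2 equiv), Cu(OAc)2·H2O (0.5 equiv), degassed AcOH, rt; preparative HPLC to remove the C-3 epimer
Reagents that add atoms: none
Why: Oxidative radical cascade (Snider-type Mn(OAc)3/Cu(OAc)2 cyclisation), in which the radical at the prenyl-bearing ring carbon adds 5-exo to the prenyl group on C-6 on the only face that centre allows (fixing both bridgeheads and, since only the exo-oriented tertiary radical can reach the second prenyl group, C-5), a second 5-exo closure forms ring C with little control at C-3 so that both epimers form and 15 is separated, and Cu(OAc)2, re-formed by Mn(OAc)3, oxidises the final tertiary radical to the isopropenyl group.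

Step 8
Reactants: 15 (1S,3R,5S,7S)-8-hydroxy-4,4,7-trimethyl-9-(2-methylpropanoyl)-3-(prop-1-en-2-yl)tricyclo[5.3.1.0^{1,5}]undec-8-ene-10,11-dione
Product: 16 (1S,3S,5S,7S)-8-hydroxy-3-(2-hydroxypropan-2-yl)-4,4,7-trimethyl-9-(2-methylpropanoyl)tricyclo[5.3.1.0^{1,5}]undec-8-ene-10,11-dione
Conditions: Mn(dpm)3 (10 mol %; dpm = 2,2,6,6-tetramethylheptane-3,5-dionate), PhSiH3 (2.5 equiv), O2 (1 atm), iPrOH/CH2Cl2, 0 °C → rt
Reagents that add atoms: dioxygen, O=O
Why: Mukaiyama hydration (metal-hydride hydrogen-atom transfer), in which Markovnikov H-atom transfer to the 1,1-disubstituted alkene gives a tertiary radical that is trapped by O2 and reduced to the tertiary alcohol, while the tetrasubstituted enol double bond is inert and no stereocentre is touched (the C-3 descriptor changes from R to S only because the substituent priorities change).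

**Compound list**

1 | methyl propanoate | CCC(=O)OC | starting material
2 | 1-tert-butyl 3-methyl 2-methylpropanedioate | COC(=O)C(C)C(=O)OC(C)(C)C | intermediate
3 | 1-bromo-3-methylbut-2-ene (prenyl bromide) | CC(C)=CCBr | starting material
4 | 1-tert-butyl 3-methyl (2R)-2-methyl-2-(3-methylbut-2-en-1-yl)propanedioate | COC(=O)[C@@](C)(CC=C(C)C)C(=O)OC(C)(C)C | intermediate
5 | methyl 3-oxobutanoate (methyl acetoacetate) | CC(=O)CC(=O)OC | starting material
6 | 2-methylbut-3-en-2-ol | CC(C)(O)C=C | starting material
7 | 2-methylbut-3-en-2-yl 3-oxobutanoate | CC(=O)CC(=O)OC(C)(C)C=C | intermediate (not isolated)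
8 | 2-acetyl-5-methylhex-4-enoic acid | CC(=O)C(CC=C(C)C)C(=O)O | intermediate (not isolated)
9 | 6-methylhept-5-en-2-one | CC(=O)CCC=C(C)C | intermediate
10 | 2-methylpropanoyl chloride | CC(C)C(=O)Cl | starting material
11 | N-methoxy-N,2-dimethylpropanamide | CC(C)C(=O)N(C)OC | intermediate
12 | 2,9-dimethyldec-8-ene-3,5-dione | CC(C)C(=O)CC(=O)CCC=C(C)C | intermediate
13 | tert-butyl (2R)-2,8-dimethyl-2,4-bis(3-methylbut-2-en-1-yl)-3,5,7-trioxononanoate (C-4 not fixed, enolised) | CC(C)C(=O)CC(=O)C(CC=C(C)C)C(=O)[C@@](C)(CC=C(C)C)C(=O)OC(C)(C)C | intermediate (not isolated)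
14 | (6R)-3,5-dihydroxy-6-methyl-4,6-bis(3-methylbut-2-en-1-yl)-2-(2-methylpropanoyl)cyclohexa-2,4-dien-1-one | CC(C)C(=O)C1=C(O)C(CC=C(C)C)=C(O)[C@@](C)(CC=C(C)C)C1=O | intermediate
15 | (1S,3R,5S,7S)-8-hydroxy-4,4,7-trimethyl-9-(2-methylpropanoyl)-3-(prop-1-en-2-yl)tricyclo[5.3.1.0^{1,5}]undec-8-ene-10,11-dione | CC(C)C(=O)C1=C(O)[C@]2(C)C[C@H]3C(C)(C)[C@@H](C(C)=C)C[C@@]3(C1=O)C2=O | intermediate
16 | (1S,3S,5S,7S)-8-hydroxy-3-(2-hydroxypropan-2-yl)-4,4,7-trimethyl-9-(2-methylpropanoyl)tricyclo[5.3.1.0^{1,5}]undec-8-ene-10,11-dione | CC(C)C(=O)C1=C(O)[C@]2(C)C[C@H]3C(C)(C)[C@@H](C(C)(C)O)C[C@@]3(C1=O)C2=O | target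

**Step count**

Total step count: 8. Longest linear sequence: 5 steps (1, 2, 6, 7, 8; the branches through step 3 or step 4, then 5, 6, 7, 8 are equally long).

**Steps most likely to fail, with fallbacks**

Step 2. A phase-transfer alkylation that must distinguish a methyl from a tert-butyl ester on an α-methyl malonate may give insufficient enantiomeric excess. The fallback is a classical resolution that sets out from 2 and comes back at 4. NaH and 3 in THF give racemic 1-tert-butyl 3-methyl 2-methyl-2-(3-methylbut-2-en-1-yl)propanedioate F1. LiOH in aqueous THF cleaves only the methyl ester to racemic 3-tert-butoxy-2-methyl-2-(3-methylbut-2-en-1-yl)-3-oxopropanoic acid F2. Crystallisation with 1-phenylethylamine (whichever enantiomer gives the less soluble salt of the (R)-acid) furnishes 1-phenylethylammonium (2R)-3-tert-butoxy-2-methyl-2-(3-methylbut-2-en-1-yl)-3-oxopropanoate F3. Acidification liberates (2R)-3-tert-butoxy-2-methyl-2-(3-methylbut-2-en-1-yl)-3-oxopropanoic acid F4, and MeI/K2CO3 in DMF re-forms the methyl ester, giving 4.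

Step 6. The one-flask γ-acylation by a hindered malonate ester and the Dieckmann closure onto a tert-butyl ester may be slow, and any attack in the reverse order would erode the enantiomeric purity. The fallback forms the two ring bonds in the opposite order with a more reactive acyl donor; it sets out from 4 (with 12) and comes back at 14. TMSOTf/2,6-lutidine in CH2Cl2 removes only the tert-butyl ester of 4 to give (2S)-3-methoxy-2-methyl-2-(3-methylbut-2-en-1-yl)-3-oxopropanoic acid F5. 1-Chloro-N,N,2-trimethylprop-1-en-1-amine converts it into methyl (2R)-3-chloro-2-methyl-2-(3-methylbut-2-en-1-yl)-3-oxopropanoate F6. MgCl2/pyridine-mediated C-acylation of 12 at its central carbon gives methyl (2S)-2,9-dimethyl-2-(3-methylbut-2-en-1-yl)-4-(2-methylpropanoyl)-3,5-dioxodec-8-enoate F7. LiN(SiMe3)2 in THF then closes C-6 of that chain onto the methyl ester to give 14. The same enantiomer results, because the carbonyl that came from the tert-butyl ester again ends next to the acyl-bearing ring carbon.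

Step 7. The cascade is expected to be low-yielding and to give both C-3 epimers in comparable amounts. The fallback replaces oxidative radical generation by a halogen-atom-transfer cascade at low temperature and also delivers the oxygen function; it sets out from 14 and comes back at 16. NBS in CH2Cl2 at −78 °C brominates the prenyl-bearing ring carbon to give (6S)-2-bromo-5-hydroxy-6-methyl-2,6-bis(3-methylbut-2-en-1-yl)-4-(2-methylpropanoyl)cyclohex-4-ene-1,3-dione F8. Et3B/air at −78 °C triggers a bromine-atom-transfer double 5-exo cyclisation to (1S,3S,5S,7S)-3-(2-bromopropan-2-yl)-8-hydroxy-4,4,7-trimethyl-9-(2-methylpropanoyl)tricyclo[5.3.1.0^{1,5}]undec-8-ene-10,11-dione F9, with the C-3 epimer again removed by HPLC. AgOTf in aqueous acetone hydrolyses the tertiary bromide to 16, so step 8 is not needed.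

**Further compounds**

F1 | step 2 | racemic 1-tert-butyl 3-methyl 2-methyl-2-(3-methylbut-2-en-1-yl)propanedioate | COC(=O)C(C)(CC=C(C)C)C(=O)OC(C)(C)C
F2 | step 2 | racemic 3-tert-butoxy-2-methyl-2-(3-methylbut-2-en-1-yl)-3-oxopropanoic acid | OC(=O)C(C)(CC=C(C)C)C(=O)OC(C)(C)C
F3 | step 2 | 1-phenylethylammonium (2R)-3-tert-butoxy-2-methyl-2-(3-methylbut-2-en-1-yl)-3-oxopropanoate (configuration of the amine not encoded in the SMILES) | CC([NH3+])c1ccccc1.[O-]C(=O)[C@@](C)(CC=C(C)C)C(=O)OC(C)(C)C
F4 | step 2 | (2R)-3-tert-butoxy-2-methyl-2-(3-methylbut-2-en-1-yl)-3-oxopropanoic acid | OC(=O)[C@@](C)(CC=C(C)C)C(=O)OC(C)(C)C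
F5 | step 6 | (2S)-3-methoxy-2-methyl-2-(3-methylbut-2-en-1-yl)-3-oxopropanoic acid | COC(=O)[C@@](C)(CC=C(C)C)C(=O)O
F6 | step 6 | methyl (2R)-3-chloro-2-methyl-2-(3-methylbut-2-en-1-yl)-3-oxopropanoate | COC(=O)[C@@](C)(CC=C(C)C)C(=O)Cl
F7 | step 6 | methyl (2S)-2,9-dimethyl-2-(3-methylbut-2-en-1-yl)-4-(2-methylpropanoyl)-3,5-dioxodec-8-enoate | COC(=O)[C@@](C)(CC=C(C)C)C(=O)C(C(=O)C(C)C)C(=O)CCC=C(C)C
F8 | step 7 | (6S)-2-bromo-5-hydroxy-6-methyl-2,6-bis(3-methylbut-2-en-1-yl)-4-(2-methylpropanoyl)cyclohex-4-ene-1,3-dione (C-2 epimers) | CC(C)C(=O)C1=C(O)[C@](C)(CC=C(C)C)C(=O)C(Br)(CC=C(C)C)C1=O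
F9 | step 7 | (1S,3S,5S,7S)-3-(2-bromopropan-2-yl)-8-hydroxy-4,4,7-trimethyl-9-(2-methylpropanoyl)tricyclo[5.3.1.0^{1,5}]undec-8-ene-10,11-dione | CC(C)C(=O)C1=C(O)[C@]2(C)C[C@H]3C(C)(C)[C@@H](C(C)(C)Br)C[C@@]3(C1=O)C2=O
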